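**Retrosynthetic overview**
- The route rests on the five-membered carbocycle: the C1 ketone, the cis C2=C3 alkene and the C4 carbinol carbon together are a (Z)-4-oxo-2-enal, that is, an oxidatively opened 2-substituted furan in which C5 is the only enolisable carbon. The C4–C5 bond is therefore cut as an intramolecular aldol and the ring unfolded to a furan.
- The furan carries the future C5 as a silylated furyl carbinol and C6 as a free hydroxyl. It comes from 2-furyllithium and (S)-2-(triethylsilyloxy)hexadecanal; the carbinol configuration is irrelevant because the enolate erases it.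
- C6 is the only stereocentre brought in, from (R)-glycidol and a tridecyl Grignard reagent; C5 and C4 are set from C6 during the ring closure.
- The cyclopentenone is the only ring and is formed in step 7; the end game is C4 silylation, C6 acetylation and global desilylation.

Key step: step 7

Assumption: ring atoms are numbered C1 (C=O), C2=C3, C4 (CHOH), C5 (C–O) and C6 (side-chain carbinol carbon); both epimers at the furyl carbinol carbon (future C5) are carried unseparated from step 4 to step 7, one being drawn, because that centre becomes the planar enolate carbon.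

**Step 1**
Reactants: 1 (R)-glycidol; 2 1-bromotridecane
Product: 4 (2S)-hexadecane-1,2-diol, via tridecylmagnesium bromide 3 (not isolated)
Conditions: Mg, THF, reflux (2 to 3, 2.5 equiv); then CuI (10 mol%), 1, THF, −30 → 0 °C; aq. NH4Cl
Reagents that add atoms: none
Why: Copper-catalysed Grignard opening of the epoxide at its unsubstituted carbon (one equivalent of 3 is first consumed by the hydroxyl) does not touch the glycidol stereocentre, which becomes C6 of the target and is called S only because the CIP priorities change.

**Step 2**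
Reactants: 4 (2S)-hexadecane-1,2-diol
Product: 5 (2S)-1,2-bis(triethylsilyloxy)hexadecane
Conditions: TESCl (2.4 equiv), imidazole, DMF, 0 °C → rt
Reagents that add atoms: chlorotriethylsilane, CC[Si](Cl)(CC)CC
Why: Exhaustive silylation of a diol with a silyl chloride and imidazole is routine and leaves the stereocentre untouched.

**Step 3**
Reactants: 5 (2S)-1,2-bis(triethylsilyloxy)hexadecane
Product: 6 (2S)-2-(triethylsilyloxy)hexadecanal
Conditions: (COCl)2, DMSO, CH2Cl2, −78 → −35 °C; then i-Pr2NEt, −78 → 0 °C
Reagents that add atoms: none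
Why: In this oxidative desilylation under Swern conditions the chlorosulfonium salt cleaves only the unhindered primary silyl ether and the alkoxysulfonium ion collapses to the aldehyde, while the secondary silyl ether survives and the hindered base at low temperature should not epimerise the alpha-silyloxy aldehyde.

**Step 4**
Reactants: 6 (2S)-2-(triethylsilyloxy)hexadecanal; 7 furan
Product: 9 (1S,2S)-1-(furan-2-yl)-2-(triethylsilyloxy)hexadecan-1-ol (with its 1R epimer), via 2-furyllithium 8 (not isolated)
Conditions: n-BuLi, THF, −78 → 0 °C (7 to 8); then 6, THF, −78 °C; aq. NH4Cl at −78 °C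
Reagents that add atoms: none
Why: C2-lithiated furan adds 1,2 to the aldehyde; Felkin–Anh control by the alpha-silyloxy group should favour the anti (1S,2S) carbinol, but the epimer ratio does not matter because this carbon becomes the enolate carbon C5 in step 7, and the cold quench limits silyl migration and enolisation of 6.

**Step 5**
Reactants: 9 (1S,2S)-1-(furan-2-yl)-2-(triethylsilyloxy)hexadecan-1-ol
Product: 10 tert-butyl{[(1S,2S)-1-(furan-2-yl)-2-(triethylsilyloxy)hexadecyl]oxy}dimethylsilane
Conditions: TBSCl, imidazole, 4-(dimethylamino)pyridine (cat.), DMF, rt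
Reagents that add atoms: tert-butyldimethylsilyl chloride, CC(C)(C)[Si](C)(C)Cl
Why: Standard silylation of the secondary furyl carbinol installs the robust ether that will stay on the C5 oxygen through the oxidation and the aldol.

**Step 6**
Reactants: 10 tert-butyl{[(1S,2S)-1-(furan-2-yl)-2-(triethylsilyloxy)hexadecyl]oxy}dimethylsilane
Product: 11 (1S,2S)-1-(tert-butyldimethylsilyloxy)-1-(furan-2-yl)hexadecan-2-ol
Conditions: HF·pyridine, pyridine, THF, 0 °C
Reagents that add atoms: none
Why: Selective desilylation: buffered HF·pyridine cleaves a triethylsilyl ether much faster than a tert-butyldimethylsilyl ether, and the weakly acidic, non-ionising medium should neither solvolyse the furfuryl ether nor move the silyl group to the freed C6 hydroxyl.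

**Step 7**
Reactants: 11 (1S,2S)-1-(tert-butyldimethylsilyloxy)-1-(furan-2-yl)hexadecan-2-ol (with its 1R epimer); 12 dioxygen
Product: 15 (4S,5S)-5-(tert-butyldimethylsilyloxy)-4-hydroxy-5-[(1S)-1-hydroxypentadecyl]cyclopent-2-en-1-one, via furan endoperoxide 13 (not isolated), via (Z)-4-oxo-2-enal 14 (not isolated)
Conditions: O2, hν (visible light), 5,10,15,20-tetraphenylporphyrin (cat.), CH2Cl2, −78 °C; Me2S, −78 → −20 °C; then MgBr2·OEt2 (3 equiv), i-Pr2NEt, CH2Cl2, −40 → 0 °C
Reagents that add atoms: none
Why: Singlet oxygen adds across the 2,5-positions of the furan in a [4+2] cycloaddition and Me2S reduces the endoperoxide 13 to the (Z)-4-oxo-2-enal 14, in which C5 is the only enolisable carbon; MgBr2 then bridges the C1 carbonyl and the C6 hydroxyl, the amine removes the C5 proton (soft enolisation), and C5 of the chelated magnesium enolate adds to the C4 aldehyde. The closest known reaction type is the photooxygenation, Me2S reduction and base-induced aldol that converts 2-substituted furans into 4-hydroxycyclopent-2-enones, together with the base isomerisation of Achmatowicz pyranones to 4,5-dihydroxycyclopentenones. The cyclopentenone ring closes in the 5-(enolendo)-exo-trig mode, since the enolate bond C1=C5 ends up inside the ring; this mode is formally disfavoured by Baldwin's rules for enolates but is the one followed by 1,4-dicarbonyl aldol cyclisations to cyclopentenones, and here the cis alkene holds C4 and C5 within bonding distance in a U-shaped O=C4–C3=C2–C1(O)=C5 array that can close like a conrotatory four-electron electrocyclisation. C5 is controlled by C6 through the six-membered O1–Mg–O6 chelate, C4 bonding to the enolate face anti to the tetradecyl chain as in Fráter–Seebach alkylations, and both C1 epimers of 11 give the same enolate, so the step is stereoconvergent. C4 is controlled by the enolate geometry that the chelate enforces: C6 sits cis to O1 and thus on the outside of the U, the aldehyde oxygen also points outward, and conrotation places the C4 hydroxyl trans to the side chain and cis to the silyloxy group, which is also the less crowded isomer if the aldol equilibrates. The step needs closure to be faster than amine-induced Z to E isomerisation of the enedione, retro-aldol loss of pentadecanal, beta-elimination and oxa-Michael attack of the C6 oxygen on the enal; the cis geometry delivered by the furan, the hindered amine, the low temperature, the poor leaving-group ability of a magnesium-bound C6 oxygen and its sequestration at O1 in the chelate are meant to secure this.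

**Step 8**
Reactants: 15 (4S,5S)-5-(tert-butyldimethylsilyloxy)-4-hydroxy-5-[(1S)-1-hydroxypentadecyl]cyclopent-2-en-1-one
Product: 16 (4S,5S)-5-(tert-butyldimethylsilyloxy)-5-[(1S)-1-hydroxypentadecyl]-4-(triethylsilyloxy)cyclopent-2-en-1-one
Conditions: TESCl (1.1 equiv), imidazole, CH2Cl2, −20 °C
Reagents that add atoms: chlorotriethylsilane, CC[Si](Cl)(CC)CC
Why: Kinetic monosilylation should pick the ring allylic C4 hydroxyl, which is flanked by the flat sp2 C3, over the C6 hydroxyl, which lies between the quaternary C5 and the alkyl chain and is hydrogen-bonded to the C1 carbonyl.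

**Step 9**
Reactants: 16 (4S,5S)-5-(tert-butyldimethylsilyloxy)-5-[(1S)-1-hydroxypentadecyl]-4-(triethylsilyloxy)cyclopent-2-en-1-one
Product: 17 (1S)-1-[(1S,5S)-1-(tert-butyldimethylsilyloxy)-2-oxo-5-(triethylsilyloxy)cyclopent-3-en-1-yl]pentadecyl acetate
Conditions: Ac2O, 4-(dimethylamino)pyridine, pyridine, CH2Cl2, 0 °C → rt
Reagents that add atoms: acetic anhydride, CC(=O)OC(C)=O
Why: Nucleophile-catalysed acetylation of the remaining hindered secondary alcohol is a standard esterification, and since C5 bears no hydrogen the mild base cannot cause beta-elimination of the C4 or C6 oxygen substituents.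

**Step 10**
Reactants: 17 (1S)-1-[(1S,5S)-1-(tert-butyldimethylsilyloxy)-2-oxo-5-(triethylsilyloxy)cyclopent-3-en-1-yl]pentadecyl acetate
Product: 18 (1S)-1-[(1R,5S)-1,5-dihydroxy-2-oxocyclopent-3-en-1-yl]pentadecyl acetate (target)
Conditions: HF·pyridine, THF, 0 °C → rt
Reagents that add atoms: none
Why: Acidic fluoride desilylation cleaves the secondary triethylsilyl ether and, more slowly, the tertiary alpha-keto tert-butyldimethylsilyl ether without generating the alkoxides that would open the ring by retro-aldol reaction or shift the acetate, and no stereocentre is touched.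

**Compound list**
1 | (R)-glycidol, (2R)-oxiran-2-ylmethanol | OC[C@@H]1CO1 | starting material
2 | 1-bromotridecane | CCCCCCCCCCCCCBr | starting material
3 | tridecylmagnesium bromide (not isolated) | CCCCCCCCCCCCC[Mg]Br | intermediate
4 | (2S)-hexadecane-1,2-diol | CCCCCCCCCCCCCC[C@H](O)CO | intermediate
5 | (2S)-1,2-bis(triethylsilyloxy)hexadecane | CCCCCCCCCCCCCC[C@H](O[Si](CC)(CC)CC)CO[Si](CC)(CC)CC | intermediate
6 | (2S)-2-(triethylsilyloxy)hexadecanal | CCCCCCCCCCCCCC[C@H](O[Si](CC)(CC)CC)C=O | intermediate
7 | furan | c1ccoc1 | starting material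
8 | 2-furyllithium (not isolated) | [Li]c1ccco1 | intermediate
9 | (1S,2S)-1-(furan-2-yl)-2-(triethylsilyloxy)hexadecan-1-ol (anti epimer drawn; carried with its (1R,2S) epimer) | CCCCCCCCCCCCCC[C@H](O[Si](CC)(CC)CC)[C@H](O)c1ccco1 | intermediate
10 | tert-butyl{[(1S,2S)-1-(furan-2-yl)-2-(triethylsilyloxy)hexadecyl]oxy}dimethylsilane (with its 1R epimer) | CCCCCCCCCCCCCC[C@H](O[Si](CC)(CC)CC)[C@H](O[Si](C)(C)C(C)(C)C)c1ccco1 | intermediate
11 | (1S,2S)-1-(tert-butyldimethylsilyloxy)-1-(furan-2-yl)hexadecan-2-ol (with its 1R epimer; key-step precursor) | CCCCCCCCCCCCCC[C@H](O)[C@H](O[Si](C)(C)C(C)(C)C)c1ccco1 | intermediate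
12 | dioxygen (sensitised to the singlet state) | O=O | starting material
13 | 1-[(1S,2S)-1-(tert-butyldimethylsilyloxy)-2-hydroxyhexadecyl]-2,3,7-trioxabicyclo[2.2.1]hept-5-ene (bridgehead and carbinol epimers; not isolated) | CCCCCCCCCCCCCC[C@H](O)[C@H](O[Si](C)(C)C(C)(C)C)C12C=CC(O1)OO2 | intermediate
14 | (2Z,5S,6S)-5-(tert-butyldimethylsilyloxy)-6-hydroxy-4-oxoicos-2-enal (with its 5R epimer; not isolated) | CCCCCCCCCCCCCC[C@H](O)[C@H](O[Si](C)(C)C(C)(C)C)C(=O)/C=C\C=O | intermediate
15 | (4S,5S)-5-(tert-butyldimethylsilyloxy)-4-hydroxy-5-[(1S)-1-hydroxypentadecyl]cyclopent-2-en-1-one (key-step product) | CCCCCCCCCCCCCC[C@H](O)[C@@]1(O[Si](C)(C)C(C)(C)C)C(=O)C=C[C@@H]1O | intermediate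
16 | (4S,5S)-5-(tert-butyldimethylsilyloxy)-5-[(1S)-1-hydroxypentadecyl]-4-(triethylsilyloxy)cyclopent-2-en-1-one | CCCCCCCCCCCCCC[C@H](O)[C@@]1(O[Si](C)(C)C(C)(C)C)C(=O)C=C[C@@H]1O[Si](CC)(CC)CC | intermediate
17 | (1S)-1-[(1S,5S)-1-(tert-butyldimethylsilyloxy)-2-oxo-5-(triethylsilyloxy)cyclopent-3-en-1-yl]pentadecyl acetate | CCCCCCCCCCCCCC[C@H](OC(C)=O)[C@@]1(O[Si](C)(C)C(C)(C)C)C(=O)C=C[C@@H]1O[Si](CC)(CC)CC | intermediate
18 | (1S)-1-[(1R,5S)-1,5-dihydroxy-2-oxocyclopent-3-en-1-yl]pentadecyl acetate, i.e. (4S,5R)-5-[(1S)-1-acetoxypentadecyl]-4,5-dihydroxycyclopent-2-en-1-one | CCCCCCCCCCCCCC[C@H](OC(C)=O)[C@@]1(O)C(=O)C=C[C@@H]1O | target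

**Step count**
Total step count: 10. Longest linear sequence: 10 steps (1 to 18).

**Steps most likely to fail**

Step 7. The amine may isomerise the (Z)-enedione to the E isomer before closure, the beta-hydroxy ketone may fragment by retro-aldol reaction, the free C6 oxygen may add to the enal, or the facial selectivity at C5 and C4 may be poor. The fallback stores the enal as a cyclic hemiacetal and keeps the C6 oxygen silylated. It sets out from 9. Achmatowicz oxidation (NBS, NaHCO3, NaOAc, THF–H2O, 0 °C) should give 6-hydroxy-2-[(1S)-1-(triethylsilyloxy)pentadecyl]-2H-pyran-3(6H)-one F1. Et3N in CH2Cl2 should isomerise it, by ring opening, enolisation towards C5 and aldol closure, to (4S,5R)-4,5-dihydroxy-5-[(1S)-1-(triethylsilyloxy)pentadecyl]cyclopent-2-en-1-one F2. Its C5 epimers would have to be separated, because C5 then rests only on 1,2-induction from C6. TBSCl and imidazole should silylate only the secondary C4 hydroxyl to give the 4-O-tert-butyldimethylsilyl ether F3. HF·pyridine with pyridine removes the triethylsilyl group to give the C5,C6-diol F4. Ac2O in pyridine acetylates the secondary C6 hydroxyl, the tertiary one being inert, to give the C6 acetate F5. HF·pyridine then frees C4, and the fallback comes back to the route at 18.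

Step 8. The two secondary hydroxyls may be discriminated poorly, giving regioisomeric and doubly silylated products. The fallback differentiates through the cis-4,5-diol instead of through sterics. It sets out from 15. Aqueous HF in MeCN removes the C5 silyl group to give (4S,5S)-4,5-dihydroxy-5-[(1S)-1-hydroxypentadecyl]cyclopent-2-en-1-one F6. PhB(OH)2 (MgSO4, CH2Cl2) should tie the cis-1,2-diol on the five-membered ring, the best boronate-binding motif in the molecule, into the cyclic 4,5-O-phenylboronate F7. Ac2O, pyridine and 4-(dimethylamino)pyridine acetylate the only free hydroxyl to give the 6-O-acetyl boronate F8. Exchange with pinacol releases the diol, and the fallback comes back to the route at 18.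

Step 10. The hindered tertiary silyl ether may cleave too slowly, with loss or migration of the acetate once conditions are forced. The fallback moves this desilylation ahead of the acetylation. It sets out from 15, which aqueous HF in MeCN converts into the triol F6 while no acetate is present. TESCl and imidazole at −20 °C, with the site selectivity already established in step 8 and an inert tertiary hydroxyl, give (4S,5S)-5-hydroxy-5-[(1S)-1-hydroxypentadecyl]-4-(triethylsilyloxy)cyclopent-2-en-1-one F9. Ac2O in pyridine gives its C6 acetate F10. Brief HF·pyridine with pyridine at 0 °C removes the secondary silyl ether, and the fallback comes back to the route at 18.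

Further compounds
F1 | step 7 | 6-hydroxy-2-[(1S)-1-(triethylsilyloxy)pentadecyl]-2H-pyran-3(6H)-one (ring epimers) | CCCCCCCCCCCCCC[C@H](O[Si](CC)(CC)CC)C1OC(O)C=CC1=O
F2 | step 7 | (4S,5R)-4,5-dihydroxy-5-[(1S)-1-(triethylsilyloxy)pentadecyl]cyclopent-2-en-1-one | CCCCCCCCCCCCCC[C@H](O[Si](CC)(CC)CC)[C@@]1(O)C(=O)C=C[C@@H]1O
F3 | step 7 | (4S,5S)-4-(tert-butyldimethylsilyloxy)-5-hydroxy-5-[(1S)-1-(triethylsilyloxy)pentadecyl]cyclopent-2-en-1-one | CCCCCCCCCCCCCC[C@H](O[Si](CC)(CC)CC)[C@@]1(O)C(=O)C=C[C@@H]1O[Si](C)(C)C(C)(C)C
F4 | step 7 | (4S,5S)-4-(tert-butyldimethylsilyloxy)-5-hydroxy-5-[(1S)-1-hydroxypentadecyl]cyclopent-2-en-1-one | CCCCCCCCCCCCCC[C@H](O)[C@@]1(O)C(=O)C=C[C@@H]1O[Si](C)(C)C(C)(C)C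
F5 | step 7 | (1S)-1-[(1S,5S)-5-(tert-butyldimethylsilyloxy)-1-hydroxy-2-oxocyclopent-3-en-1-yl]pentadecyl acetate | CCCCCCCCCCCCCC[C@H](OC(C)=O)[C@@]1(O)C(=O)C=C[C@@H]1O[Si](C)(C)C(C)(C)C
F6 | step 8 | (4S,5S)-4,5-dihydroxy-5-[(1S)-1-hydroxypentadecyl]cyclopent-2-en-1-one | CCCCCCCCCCCCCC[C@H](O)[C@@]1(O)C(=O)C=C[C@@H]1O
F7 | step 8 | cyclic 4,5-O-phenylboronate of F6 | CCCCCCCCCCCCCC[C@H](O)[C@@]1(OB(c2ccccc2)O3)C(=O)C=C[C@@H]13
F8 | step 8 | 6-O-acetyl derivative of the cyclic 4,5-O-phenylboronate | CCCCCCCCCCCCCC[C@H](OC(C)=O)[C@@]1(OB(c2ccccc2)O3)C(=O)C=C[C@@H]13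
F9 | step 10 | (4S,5S)-5-hydroxy-5-[(1S)-1-hydroxypentadecyl]-4-(triethylsilyloxy)cyclopent-2-en-1-one | CCCCCCCCCCCCCC[C@H](O)[C@@]1(O)C(=O)C=C[C@@H]1O[Si](CC)(CC)CC
F10 | step 10 | (1S)-1-[(1S,5S)-1-hydroxy-2-oxo-5-(triethylsilyloxy)cyclopent-3-en-1-yl]pentadecyl acetate | CCCCCCCCCCCCCC[C@H](OC(C)=O)[C@@]1(O)C(=O)C=C[C@@H]1O[Si](CC)(CC)CC
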